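**Plan**

- Retrosynthesis: after removal of the C6 O-benzyl group and the C2=C3 unsaturation, the pyranone (ring C) is opened at O1–C2 (oxa-Michael). The resulting aryl α-arylvinyl ketone is cut at both C4–C4a and C3–C4, which leaves a ring A aryl iodide, carbon monoxide and a 1-arylvinylboronate carrying ring B.
- Enabling feature: C4 is a lone carbonyl carbon lying between C4a and C3. C4a is the ring A carbon ortho to the O1-bearing C8a and para to the C7 methoxy, which is where 4-(benzyloxy)-3-methoxyphenol takes up iodine.
- Forward: the ring A iodide comes from O-benzylvanillin (Dakin-type oxidation, iodination, MOM protection) and the boronate from 3',4',5'-trimethoxyacetophenone (enol triflate, Miyaura borylation). The three-component carbonylative coupling joins the chain without closing a ring; ring C then closes at oxygen, is dehydrogenated, and the benzyl ether is removed last.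
- Remark: the phenol is carried through the coupling as its methoxymethyl ether, so that neither phenoxycarbonylation nor premature oxa-Michael closure can compete.
- Stereochemistry: the target has no stereocentre; C3 of the intermediate isoflavanone is formed racemic and is erased by the dehydrogenation.

Key step: step 6

**Route**

Step 1
Reactants: 1 4-(benzyloxy)-3-methoxybenzaldehyde (O-benzylvanillin)
Product: 3 4-(benzyloxy)-3-methoxyphenol, via aryl formate 2 (not isolated)
Conditions: mCPBA, CH2Cl2, 0 °C to rt; aq. NaHCO3 wash; then K2CO3 (cat.), MeOH, rt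
Reagents that add atoms: 3-chloroperoxybenzoic acid (mCPBA), O=C(OO)c1cccc(Cl)c1
Why: Baeyer–Villiger (Dakin-type) oxidation, in which the electron-rich 4-alkoxyaryl group migrates in the Criegee adduct of the aldehyde to give the aryl formate, which carbonate-catalysed methanolysis converts to the phenol.

Step 2
Reactants: 3 4-(benzyloxy)-3-methoxyphenol
Product: 4 4-(benzyloxy)-2-iodo-5-methoxyphenol
Conditions: NIS (1.0 equiv), MeCN, 0 °C
Reagents that add atoms: N-iodosuccinimide, O=C1CCC(=O)N1I
Why: Electrophilic aromatic iodination of the phenol should go to the unhindered carbon ortho to OH and para to OMe (the future C4a) rather than to the crowded position between OH and OMe.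

Step 3
Reactants: 4 4-(benzyloxy)-2-iodo-5-methoxyphenol
Product: 5 1-(benzyloxy)-5-iodo-2-methoxy-4-(methoxymethoxy)benzene
Conditions: MOMCl, iPr2NEt, CH2Cl2, 0 °C to rt
Reagents that add atoms: chloromethyl methyl ether, COCCl
Why: O-Alkylation of the phenol with MOMCl under amine base (acetal protection) masks the hydroxyl in a form that is stable to the basic palladium step and is later removed by mild acid without touching the benzyl ether.

Step 4
Reactants: 6 1-(3,4,5-trimethoxyphenyl)ethan-1-one (3',4',5'-trimethoxyacetophenone)
Product: 7 1-(3,4,5-trimethoxyphenyl)ethenyl trifluoromethanesulfonate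
Conditions: KN(SiMe3)2, THF, −78 °C; then PhNTf2, −78 to 0 °C; used promptly
Reagents that add atoms: N-phenylbis(trifluoromethanesulfonimide), O=S(=O)(N(c1ccccc1)S(=O)(=O)C(F)(F)F)C(F)(F)F
Why: Enol triflate formation by kinetic enolisation of the methyl ketone and O-sulfonylation of the potassium enolate with PhNTf2 avoids the strongly acidic medium that Tf2O would impose on the electron-rich arene.

Step 5
Reactants: 7 1-(3,4,5-trimethoxyphenyl)ethenyl trifluoromethanesulfonate; 8 bis(pinacolato)diboron
Product: 9 4,4,5,5-tetramethyl-2-[1-(3,4,5-trimethoxyphenyl)ethenyl]-1,3,2-dioxaborolane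
Conditions: PdCl2(PPh3)2 (3 mol%), PPh3 (6 mol%), KOPh (1.5 equiv), toluene, 50 °C
Reagents that add atoms: bis(pinacolato)diboron (8), CC1(C)OB(OC1(C)C)B1OC(C)(C)C(C)(C)O1
Why: Miyaura borylation of an alkenyl triflate, in which zerovalent palladium inserts into the C–OTf bond, phenoxide-assisted transmetalation with the diboron follows and reductive elimination gives the 1,1-disubstituted alkenylboronate, KOPh being the base that keeps follow-on Suzuki homocoupling low.

Step 6
Reactants: 5 1-(benzyloxy)-5-iodo-2-methoxy-4-(methoxymethoxy)benzene; 9 4,4,5,5-tetramethyl-2-[1-(3,4,5-trimethoxyphenyl)ethenyl]-1,3,2-dioxaborolane; 10 carbon monoxide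
Product: 11 1-[5-(benzyloxy)-4-methoxy-2-(methoxymethoxy)phenyl]-2-(3,4,5-trimethoxyphenyl)prop-2-en-1-one
Conditions: CO (5 bar), PdCl2(dppf) (5 mol%), K2CO3 (3 equiv), anisole–H2O (20:1), 80 °C
Reagents that add atoms: carbon monoxide (10), [C-]#[O+]
Why: Zerovalent palladium formed in situ inserts into the C4a–I bond of 5, the arylpalladium iodide takes up CO by migratory insertion to the aroylpalladium species, base-assisted transmetalation delivers the 1-arylvinyl group of 9 and reductive elimination releases the ketone, so that C4–C4a and C3–C4 arise in one operation. The closest known reaction type is the carbonylative Suzuki–Miyaura coupling of aryl iodides with alkenylboron reagents to aryl vinyl ketones. No ring closes and no stereocentre is created; the masked phenol oxygen can neither add to the enone nor intercept the aroylpalladium species. The selectivity needed is carbonylative over direct aryl–vinyl coupling, which the substrate supports because the electron-rich, ortho-alkoxy aryl group migrates readily to CO while the 1,1-disubstituted boronate transmetalates slowly, and CO pressure with the wide-bite-angle dppf ligand reinforces it. The benzyl, methyl and methoxymethyl ethers should be inert to the carbonate base.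

Step 7
Reactants: 11 1-[5-(benzyloxy)-4-methoxy-2-(methoxymethoxy)phenyl]-2-(3,4,5-trimethoxyphenyl)prop-2-en-1-one
Product: 13 rac-6-(benzyloxy)-7-methoxy-3-(3,4,5-trimethoxyphenyl)-2,3-dihydro-4H-chromen-4-one, via free phenol enone 12 (not isolated)
Conditions: TsOH·H2O (20 mol%), MeOH–THF (3:1), 50 °C; then K2CO3 (50 mol%), rt
Reagents that add atoms: none
Why: Acid-catalysed methanolysis of the aryl methoxymethyl acetal frees the phenol ortho to the ketone, and catalytic carbonate then triggers the 6-endo-trig intramolecular oxa-Michael addition of the phenoxide to the α-methylene ketone, the established closing stage of isoflavanone syntheses, with C3 formed racemic and erased in step 8.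

Step 8
Reactants: 13 rac-6-(benzyloxy)-7-methoxy-3-(3,4,5-trimethoxyphenyl)-2,3-dihydro-4H-chromen-4-one
Product: 14 6-(benzyloxy)-7-methoxy-3-(3,4,5-trimethoxyphenyl)-4H-chromen-4-one
Conditions: DDQ (1.5 equiv), 1,4-dioxane, reflux
Reagents that add atoms: none
Why: DDQ dehydrogenation of an isoflavanone to the isoflavone is driven by formation of the aromatic 4-pyranone, and the unactivated aryl benzyl ether should not be cleaved by the quinone.

Step 9
Reactants: 14 6-(benzyloxy)-7-methoxy-3-(3,4,5-trimethoxyphenyl)-4H-chromen-4-one
Product: 15 6-hydroxy-7-methoxy-3-(3,4,5-trimethoxyphenyl)-4H-chromen-4-one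
Conditions: H2 (1 atm), 10% Pd/C, EtOAc–MeOH, rt, stopped at full conversion
Reagents that add atoms: none
Why: Catalytic hydrogenolysis of the aryl benzyl ether should free the C6 hydroxyl under conditions in which the vinylogous-ester C2=C3 bond of the chromone is reduced only slowly.

**Compound list**

1 | 4-(benzyloxy)-3-methoxybenzaldehyde | COc1cc(C=O)ccc1OCc1ccccc1 | starting material
2 | 4-(benzyloxy)-3-methoxyphenyl formate | COc1cc(OC=O)ccc1OCc1ccccc1 | intermediate (not isolated)
3 | 4-(benzyloxy)-3-methoxyphenol | COc1cc(O)ccc1OCc1ccccc1 | intermediate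
4 | 4-(benzyloxy)-2-iodo-5-methoxyphenol | COc1cc(O)c(I)cc1OCc1ccccc1 | intermediate
5 | 1-(benzyloxy)-5-iodo-2-methoxy-4-(methoxymethoxy)benzene | COCOc1cc(OC)c(OCc2ccccc2)cc1I | intermediate
6 | 1-(3,4,5-trimethoxyphenyl)ethan-1-one | CC(=O)c1cc(OC)c(OC)c(OC)c1 | starting material
7 | 1-(3,4,5-trimethoxyphenyl)ethenyl trifluoromethanesulfonate | C=C(OS(=O)(=O)C(F)(F)F)c1cc(OC)c(OC)c(OC)c1 | intermediate
8 | bis(pinacolato)diboron | CC1(C)OB(OC1(C)C)B1OC(C)(C)C(C)(C)O1 | starting material
9 | 4,4,5,5-tetramethyl-2-[1-(3,4,5-trimethoxyphenyl)ethenyl]-1,3,2-dioxaborolane | C=C(B1OC(C)(C)C(C)(C)O1)c1cc(OC)c(OC)c(OC)c1 | intermediate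
10 | carbon monoxide | [C-]#[O+] | starting material
11 | 1-[5-(benzyloxy)-4-methoxy-2-(methoxymethoxy)phenyl]-2-(3,4,5-trimethoxyphenyl)prop-2-en-1-one | C=C(C(=O)c1cc(OCc2ccccc2)c(OC)cc1OCOC)c1cc(OC)c(OC)c(OC)c1 | intermediate
12 | 1-[5-(benzyloxy)-2-hydroxy-4-methoxyphenyl]-2-(3,4,5-trimethoxyphenyl)prop-2-en-1-one | C=C(C(=O)c1cc(OCc2ccccc2)c(OC)cc1O)c1cc(OC)c(OC)c(OC)c1 | intermediate (not isolated)
13 | rac-6-(benzyloxy)-7-methoxy-3-(3,4,5-trimethoxyphenyl)-2,3-dihydro-4H-chromen-4-one | COc1cc2OCC(c3cc(OC)c(OC)c(OC)c3)C(=O)c2cc1OCc1ccccc1 | intermediate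
14 | 6-(benzyloxy)-7-methoxy-3-(3,4,5-trimethoxyphenyl)-4H-chromen-4-one | COc1cc2occ(-c3cc(OC)c(OC)c(OC)c3)c(=O)c2cc1OCc1ccccc1 | intermediate
15 | 6-hydroxy-7-methoxy-3-(3,4,5-trimethoxyphenyl)-4H-chromen-4-one | COc1cc2occ(-c3cc(OC)c(OC)c(OC)c3)c(=O)c2cc1O | target

**Step count**

Total: 9 steps. Longest linear sequence: 7 steps (steps 1, 2, 3, 6, 7, 8, 9 from compound 1); the boronate branch (steps 4 and 5) joins at step 6.

**Steps most likely to fail**

Step 6. Direct aryl–vinyl coupling may outrun CO uptake, the hindered boronate may be lost by protodeboronation before it transmetalates, or the product enone may be consumed by Heck-type addition of organopalladium species. The fallback forms the two bonds to C4 one after the other, still with CO as the source of C4. Setting out from 5, palladium-catalysed aminocarbonylation (Pd(OAc)2, Xantphos, CO 1 atm, MeNHOMe·HCl, Na2CO3, toluene, 80 °C) should give the Weinreb amide 5-(benzyloxy)-N,4-dimethoxy-2-(methoxymethoxy)-N-methylbenzamide F1. Addition of (3,4,5-trimethoxybenzyl)magnesium chloride F2, prepared from commercial 3,4,5-trimethoxybenzyl chloride and Mg turnings in THF at 0 °C, should give the deoxybenzoin 1-[5-(benzyloxy)-4-methoxy-2-(methoxymethoxy)phenyl]-2-(3,4,5-trimethoxyphenyl)ethan-1-one F3. α-Methylenation of this ketone (paraformaldehyde, diisopropylammonium trifluoroacetate, THF, reflux) comes back to the route at 11.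

Step 5. The electron-rich α-aryl vinyl triflate may ionise or eliminate to the arylalkyne, the boronate may couple with unreacted triflate to a diene, or it may protodeboronate on purification. The fallback avoids both the triflate and palladium. Setting out from 6, condensation with 2,4,6-triisopropylbenzenesulfonohydrazide (MeOH, cat. HCl, rt) should give (E)-N'-[1-(3,4,5-trimethoxyphenyl)ethylidene]-2,4,6-triisopropylbenzenesulfonohydrazide F4. A Shapiro reaction (n-BuLi, 2.2 equiv, THF, −78 to 0 °C) would generate 1-(3,4,5-trimethoxyphenyl)vinyllithium F5, which is trapped at −78 °C with 2-isopropoxy-4,4,5,5-tetramethyl-1,3,2-dioxaborolane to come back to the route at 9.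

Step 9. Hydrogen may add to the C2=C3 bond of the chromone faster than expected, returning isoflavanone-type material alongside debenzylation. The fallback replaces reductive cleavage by Lewis-acid debenzylation with a cation scavenger: setting out from 14, BCl3 and pentamethylbenzene in CH2Cl2 at −78 °C should remove the benzyl group selectively over the methyl ethers and arrive directly at 15, with no new intermediate.

**Further compounds**

F1 | step 6 | 5-(benzyloxy)-N,4-dimethoxy-2-(methoxymethoxy)-N-methylbenzamide | CON(C)C(=O)c1cc(OCc2ccccc2)c(OC)cc1OCOC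
F2 | step 6 | (3,4,5-trimethoxybenzyl)magnesium chloride | COc1cc(C[Mg]Cl)cc(OC)c1OC
F3 | step 6 | 1-[5-(benzyloxy)-4-methoxy-2-(methoxymethoxy)phenyl]-2-(3,4,5-trimethoxyphenyl)ethan-1-one | COCOc1cc(OC)c(OCc2ccccc2)cc1C(=O)Cc1cc(OC)c(OC)c(OC)c1
F4 | step 5 | (E)-N'-[1-(3,4,5-trimethoxyphenyl)ethylidene]-2,4,6-triisopropylbenzenesulfonohydrazide | C/C(=N\NS(=O)(=O)c1c(C(C)C)cc(C(C)C)cc1C(C)C)c1cc(OC)c(OC)c(OC)c1
F5 | step 5 | 1-(3,4,5-trimethoxyphenyl)vinyllithium | [Li]C(=C)c1cc(OC)c(OC)c(OC)c1
F0 | step 9 | none | none
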